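**Retrosynthetic overview**

- The strategy rests on the dihydropyran ring of the 2,2-dimethylchroman-3-ol. O1, C8a, C4a and C4 are the four atoms of an o-quinone methide built from the para-hydroxyl of a protected phloroacetophenone and one formaldehyde carbon. C2 (gem-dimethyl) and C3 (carbinol) are a trisubstituted alkene that carries boron at C3 as a masked hydroxyl.
- Last disconnection: the C8–CH2–C3' methylene bridge, made by a Mannich/conjugate-addition union of the debenzylated chromanol with 6-ethyl-4-hydroxy-5-methylpyran-2-one.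
- The chroman comes from a three-component (4+2) annulation of 1-[2,6-bis(benzyloxy)-4-hydroxyphenyl]ethanone, formaldehyde and the 2-methylprop-1-enyl pinacol boronate, followed by C–B to C–O oxidation with retention.
- The pyranone comes from γ-acylation of a β-keto ester dianion and enol lactonisation.
- Ring order: the aromatic ring is bought; the dihydropyran ring closes in step 4; the pyranone ring closes in step 8; the two halves are joined in step 9.

Key step: step 4

Assumption: the sense of induction of the chiral acid in step 4 cannot be predicted, so the catalyst antipode that gives the (3R)-boronate is to be found in a first screen, and the route is written for that antipode.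

**Route**

Step 1
Reactants: 1 2',4',6'-trihydroxyacetophenone (dried)
Product: 2 1-[2,6-dihydroxy-4-(methoxymethoxy)phenyl]ethanone
Conditions: MOMCl (1.05 equiv), iPr2NEt (1.1 equiv), CH2Cl2/THF, 0 °C
Reagents that add atoms: chloromethyl methyl ether (MOMCl), COCCl
Why: The 4-hydroxyl is the most acidic one and the only one not hydrogen-bonded to the ketone, so one equivalent of the chloro ether with a hindered amine should etherify it preferentially (Williamson-type O-alkylation).

Step 2
Reactants: 2 1-[2,6-dihydroxy-4-(methoxymethoxy)phenyl]ethanone; 3 benzyl bromide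
Product: 4 1-[2,6-bis(benzyloxy)-4-(methoxymethoxy)phenyl]ethanone
Conditions: BnBr (2.5 equiv), K2CO3, Bu4NI (cat.), DMF, 70 °C
Reagents that add atoms: benzyl bromide (second equivalent of 3, for the second hydroxyl), BrCc1ccccc1
Why: Twofold Williamson etherification under forcing carbonate/DMF conditions should overcome the phenol–ketone hydrogen bonds and favour O- over C-benzylation at both chelated hydroxyls, while the acetal ether is stable to base.

Step 3
Reactants: 4 1-[2,6-bis(benzyloxy)-4-(methoxymethoxy)phenyl]ethanone
Product: 5 1-[2,6-bis(benzyloxy)-4-hydroxyphenyl]ethanone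
Conditions: HCl (cat.), MeOH, 50 °C
Reagents that add atoms: none
Why: Acid-catalysed acetal exchange removes the methoxymethyl group as dimethoxymethane, and benzyl ethers and the ketone are inert to dilute methanolic acid.

Step 4
Reactants: 5 1-[2,6-bis(benzyloxy)-4-hydroxyphenyl]ethanone; 6 formaldehyde (charged as paraformaldehyde); 7 4,4,5,5-tetramethyl-2-(2-methylprop-1-en-1-yl)-1,3,2-dioxaborolane
Product: 10 1-[(3R)-5,7-bis(benzyloxy)-2,2-dimethyl-3-(4,4,5,5-tetramethyl-1,3,2-dioxaborolan-2-yl)chroman-6-yl]ethanone, via hydroxymethylphenol 8 (not isolated), via o-quinone methide 9 (not isolated)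
Conditions: 5 and (CH2O)n (1.1 equiv) added in portions to 7 (5 equiv), confined chiral Brønsted acid (BINOL-derived N-triflyl imidodiphosphorimidate with 3,3'-bis[3,5-bis(trifluoromethyl)phenyl] groups, 5–10 mol %), 5 Å MS, CHCl3, 0 °C to rt
Reagents that add atoms: none
Why: Proposed new method: the acid hydroxymethylates 5 ortho to its only free hydroxyl and dehydrates 8 to the ion-paired o-quinone methide 9; the methylene terminus of 9 is attacked by the boron-bearing alkene carbon, so that positive charge builds on the dimethyl carbon (tertiary and β to the C–B bond), and the quinone methide oxygen closes onto that carbon, forming C4a–C4, C4–C3 and O1–C2 and closing the dihydropyran ring in a six-membered, asynchronous inverse-electron-demand oxa-(4+2) mode. The closest known reaction types are chiral phosphoric acid-catalysed (4+2) cycloadditions of o-quinone methides (from o-hydroxybenzyl alcohols) with styrenes, enamides or enol ethers, and phenol–formaldehyde–alkene chroman syntheses; an alkenylboronate as the 2π partner and its enantiocontrol are untested. The C3 stereocentre is fixed in the C4–C3 bond-forming event by which enantiotopic alkene face the confined chiral anion, hydrogen-bonded to the quinone methide oxygen, allows to approach, and the (3R) sense is secured by the choice of catalyst antipode. Regioselectivity comes from the substrate: only the para hydroxyl is free, its two ortho carbons are equivalent, and the alkene polarity (cation at CMe2, boron at C3) gives the 2,2-dimethyl-3-boryl orientation that an enol ether would reverse. The step also needs chemoselectivity (alkene trapping over attack by a second phenol or a Prins reaction of formaldehyde with 7, and ring closure over loss of boron from the β-boryl cation), which is addressed by excess boronate, portionwise dosing of 5 and formaldehyde, a non-nucleophilic counter-anion and molecular sieves.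

Step 5
Reactants: 10 1-[(3R)-5,7-bis(benzyloxy)-2,2-dimethyl-3-(4,4,5,5-tetramethyl-1,3,2-dioxaborolan-2-yl)chroman-6-yl]ethanone
Product: 12 1-[(3R)-5,7-bis(benzyloxy)-3-hydroxy-2,2-dimethylchroman-6-yl]ethanone, via borate ester 11 (not isolated)
Conditions: NaBO3·4H2O (5 equiv), THF/H2O, 0 °C to rt
Reagents that add atoms: sodium perborate tetrahydrate, [Na+].[O-]OB=O.O.O.O.O
Why: Peroxide oxidation of the secondary alkylboronate proceeds by 1,2-migration of C3 from boron to oxygen with retention, so (3R)-10 should give (3R)-12; the mild perborate should favour migration over β-elimination of the aryloxy group and leave the hindered, fully etherified aryl ketone untouched.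

Step 6
Reactants: 12 1-[(3R)-5,7-bis(benzyloxy)-3-hydroxy-2,2-dimethylchroman-6-yl]ethanone
Product: 13 1-[(3R)-3,5,7-trihydroxy-2,2-dimethylchroman-6-yl]ethanone
Conditions: H2 (1 atm), 10% Pd/C, EtOAc/MeOH, rt
Reagents that add atoms: none
Why: Catalytic hydrogenolysis cleaves both benzyl ethers, while the chelated aryl ketone and the non-benzylic C3 carbinol (stereocentre untouched) should be inert.

Step 7
Reactants: 14 methyl 3-oxopentanoate; 15 N-methoxy-N-methylpropanamide
Product: 17 methyl 4-methyl-3,5-dioxoheptanoate, via dianion 16 (not isolated)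
Conditions: 14 (2.2 equiv), NaH, THF, 0 °C; n-BuLi, 0 °C; then 15 (1.0 equiv), 0 °C to rt; aq. HCl
Reagents that add atoms: none
Why: γ-Acylation of the β-keto ester dianion (Claisen-type condensation) occurs at the more reactive terminal carbanion; the chelated Weinreb tetrahedral intermediate prevents over-addition, and the excess dianion absorbs the acidic product protons.

Step 8
Reactants: 17 methyl 4-methyl-3,5-dioxoheptanoate
Product: 18 6-ethyl-4-hydroxy-5-methyl-2H-pyran-2-one
Conditions: DBU (1.2 equiv), toluene, 90 °C; then aq. HCl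
Reagents that add atoms: none
Why: Base-mediated enol lactonisation (intramolecular transesterification of the C5 enol onto the methyl ester) of a 3,5-dioxo ester is the standard closure to a 4-hydroxy-2-pyranone.

Step 9
Reactants: 13 1-[(3R)-3,5,7-trihydroxy-2,2-dimethylchroman-6-yl]ethanone; 18 6-ethyl-4-hydroxy-5-methyl-2H-pyran-2-one
Product: 21 3-{[(3R)-6-acetyl-3,5,7-trihydroxy-2,2-dimethylchroman-8-yl]methyl}-6-ethyl-4-hydroxy-5-methyl-2H-pyran-2-one (CNP0314185.1), via Mannich base 19 (not isolated), via methylidenepyrandione 20 (not isolated)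
Conditions: 18 (1.5 equiv), dimethylmethylideneammonium iodide (1.5 equiv), MeCN, rt, 1 h; then 13, 50 °C
Reagents that add atoms: dimethylmethylideneammonium iodide (Eschenmoser's salt), C=[N+](C)C.[I-]
Why: A Mannich reaction at pyranone C3 followed by loss of dimethylamine gives the methylidene pyrandione, which undergoes Friedel–Crafts-type conjugate addition by C8, the only free aromatic position of 13; converting all of 18 to 19 before 13 is added leaves no free pyranone nucleophile for self-coupling, and the C3 stereocentre is not involved.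

**Compound list**

1 | 2',4',6'-trihydroxyacetophenone | CC(=O)c1c(O)cc(O)cc1O | starting material
2 | 1-[2,6-dihydroxy-4-(methoxymethoxy)phenyl]ethanone | CC(=O)c1c(O)cc(OCOC)cc1O | intermediate
3 | benzyl bromide | BrCc1ccccc1 | starting material
4 | 1-[2,6-bis(benzyloxy)-4-(methoxymethoxy)phenyl]ethanone | CC(=O)c1c(OCc2ccccc2)cc(OCOC)cc1OCc3ccccc3 | intermediate
5 | 1-[2,6-bis(benzyloxy)-4-hydroxyphenyl]ethanone | CC(=O)c1c(OCc2ccccc2)cc(O)cc1OCc3ccccc3 | intermediate
6 | formaldehyde (as paraformaldehyde) | C=O | starting material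
7 | 4,4,5,5-tetramethyl-2-(2-methylprop-1-en-1-yl)-1,3,2-dioxaborolane | CC(C)=CB1OC(C)(C)C(C)(C)O1 | starting material
8 | 1-[2,6-bis(benzyloxy)-4-hydroxy-3-(hydroxymethyl)phenyl]ethanone | CC(=O)c1c(OCc2ccccc2)cc(O)c(CO)c1OCc3ccccc3 | intermediate
9 | 4-acetyl-3,5-bis(benzyloxy)-6-methylidenecyclohexa-2,4-dien-1-one | CC(=O)C1=C(OCc2ccccc2)C(=C)C(=O)C=C1OCc3ccccc3 | intermediate
10 | 1-[(3R)-5,7-bis(benzyloxy)-2,2-dimethyl-3-(4,4,5,5-tetramethyl-1,3,2-dioxaborolan-2-yl)chroman-6-yl]ethanone | CC(=O)c1c(OCc3ccccc3)cc2OC(C)(C)[C@H](B4OC(C)(C)C(C)(C)O4)Cc2c1OCc5ccccc5 | intermediate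
11 | 1-[(3R)-5,7-bis(benzyloxy)-2,2-dimethyl-3-[(4,4,5,5-tetramethyl-1,3,2-dioxaborolan-2-yl)oxy]chroman-6-yl]ethanone | CC(=O)c1c(OCc3ccccc3)cc2OC(C)(C)[C@H](OB4OC(C)(C)C(C)(C)O4)Cc2c1OCc5ccccc5 | intermediate
12 | 1-[(3R)-5,7-bis(benzyloxy)-3-hydroxy-2,2-dimethylchroman-6-yl]ethanone | CC(=O)c1c(OCc3ccccc3)cc2OC(C)(C)[C@H](O)Cc2c1OCc4ccccc4 | intermediate
13 | 1-[(3R)-3,5,7-trihydroxy-2,2-dimethylchroman-6-yl]ethanone | CC(=O)c1c(O)cc2OC(C)(C)[C@H](O)Cc2c1O | intermediate
14 | methyl 3-oxopentanoate | CCC(=O)CC(=O)OC | starting material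
15 | N-methoxy-N-methylpropanamide | CCC(=O)N(C)OC | starting material
16 | sodium lithium dianion of methyl 3-oxopentanoate | CC=C([O-])C=C([O-])OC.[Na+].[Li+] | intermediate
17 | methyl 4-methyl-3,5-dioxoheptanoate | CCC(=O)C(C)C(=O)CC(=O)OC | intermediate
18 | 6-ethyl-4-hydroxy-5-methyl-2H-pyran-2-one | CCc1oc(=O)cc(O)c1C | intermediate
19 | 3-[(dimethylamino)methyl]-6-ethyl-4-hydroxy-5-methyl-2H-pyran-2-one | CCc1oc(=O)c(CN(C)C)c(O)c1C | intermediate
20 | 6-ethyl-5-methyl-3-methylidene-2H-pyran-2,4(3H)-dione | CCC1=C(C)C(=O)C(=C)C(=O)O1 | intermediate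
21 | 3-{[(3R)-6-acetyl-3,5,7-trihydroxy-2,2-dimethylchroman-8-yl]methyl}-6-ethyl-4-hydroxy-5-methyl-2H-pyran-2-one | CCc1oc(=O)c(Cc2c(O)c(C(C)=O)c(O)c3c2OC(C)(C)[C@H](O)C3)c(O)c1C | target

**Count**

Total steps: 9. Longest linear sequence: 7 (steps 1–6 and 9); steps 7–8 form the pyranone branch.

**Steps most likely to fail**

1. Step 4. The o-quinone methide may be intercepted by unreacted phenol to give methylene-bridged dimers. The β-boryl cation may lose boron instead of closing the ring. The alkenylboronate may be consumed by protonation or by a Prins reaction with formaldehyde. Discrimination of the alkene faces may be poor. Fallback from 5 to 13, by known chemistry: O-alkylation of 5 with 3-chloro-3-methylbut-1-yne (K2CO3, KI, acetone, reflux) gives 1-[2,6-bis(benzyloxy)-4-[(2-methylbut-3-yn-2-yl)oxy]phenyl]ethanone F1. Heating in N,N-diethylaniline at about 150 °C (aryl propargyl Claisen rearrangement, 1,5-hydrogen shift, oxa-6π electrocyclisation) gives 1-[5,7-bis(benzyloxy)-2,2-dimethyl-2H-chromen-6-yl]ethanone F2. Jacobsen–Katsuki epoxidation with (R,R)-N,N'-bis(3,5-di-tert-butylsalicylidene)cyclohexane-1,2-diaminomanganese chloride (trivalent manganese), NaOCl and 4-phenylpyridine N-oxide in CH2Cl2 at 0 °C gives 1-[(3R,4R)-5,7-bis(benzyloxy)-3,4-epoxy-2,2-dimethylchroman-6-yl]ethanone F3. The acid-labile epoxide is hydrogenated without purification (H2, 10% Pd/C, EtOAc, trace Et3N): hydrogenolysis of the benzylic C4–O bond and of both benzyl ethers gives 13, and the route continues with step 9.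

2. Step 9. The methylidene pyrandione may couple with pyranone instead of the chroman, or the components may cross-couple unselectively. Fallback from 13 to 21, with the roles of electrophile and nucleophile exchanged: 13 is aminomethylated at C8 with dimethylmethylideneammonium iodide alone (MeCN, rt) and the product is isolated as 1-[(3R)-8-[(dimethylamino)methyl]-3,5,7-trihydroxy-2,2-dimethylchroman-6-yl]ethanone F4. Heating F4 with 18 in dioxane at 90–100 °C expels dimethylamine to give the chroman o-quinone methide, which is trapped at pyranone C3 to give 21.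

3. Step 1 (and the benzylation that depends on it). Alkylation may go beyond one hydroxyl or occur at a chelated hydroxyl, and C-benzylation may intrude in step 2. Fallback from 1 to 5, with steric differentiation and neutral benzylation: TIPSCl (1.05 equiv) and imidazole in DMF at 0 °C silylate the unhindered 4-hydroxyl to give 1-[2,6-dihydroxy-4-(triisopropylsilyloxy)phenyl]ethanone F5. Double Mitsunobu etherification (BnOH, PPh3, DIAD, THF) gives 1-[2,6-bis(benzyloxy)-4-(triisopropylsilyloxy)phenyl]ethanone F6. Tetrabutylammonium fluoride in THF at 0 °C then gives 5.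

**Further compounds**

F1 | step 4 | 1-[2,6-bis(benzyloxy)-4-[(2-methylbut-3-yn-2-yl)oxy]phenyl]ethanone | CC(=O)c1c(OCc2ccccc2)cc(OC(C)(C)C#C)cc1OCc3ccccc3
F2 | step 4 | 1-[5,7-bis(benzyloxy)-2,2-dimethyl-2H-chromen-6-yl]ethanone | CC(=O)c1c(OCc3ccccc3)cc2OC(C)(C)C=Cc2c1OCc4ccccc4
F3 | step 4 | 1-[(3R,4R)-5,7-bis(benzyloxy)-3,4-epoxy-2,2-dimethylchroman-6-yl]ethanone | CC(=O)c1c(OCc3ccccc3)cc2OC(C)(C)[C@@H]4O[C@@H]4c2c1OCc5ccccc5
F4 | step 9 | 1-[(3R)-8-[(dimethylamino)methyl]-3,5,7-trihydroxy-2,2-dimethylchroman-6-yl]ethanone | CC(=O)c1c(O)c(CN(C)C)c2OC(C)(C)[C@H](O)Cc2c1O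
F5 | step 1 | 1-[2,6-dihydroxy-4-(triisopropylsilyloxy)phenyl]ethanone | CC(=O)c1c(O)cc(O[Si](C(C)C)(C(C)C)C(C)C)cc1O
F6 | step 1 | 1-[2,6-bis(benzyloxy)-4-(triisopropylsilyloxy)phenyl]ethanone | CC(=O)c1c(OCc2ccccc2)cc(O[Si](C(C)C)(C(C)C)C(C)C)cc1OCc3ccccc3
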